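**Retrosynthetic overview**

- The target is opened at no bond but closed in thought: joining the oxygen of the C3 CH2OH group to the benzylic CH2 carbon on C4 of the oxolane (O1, C2 aryl, C3, C4, C5) gives the twofold-symmetric exo,exo-2,6-diaryl-3,7-dioxabicyclo[3.3.0]octane, so the last step is hydrogenolysis of one of its two equivalent benzylic C–O bonds.
- The feature the strategy rests on: in that bicycle C4–C5–C1–C8 (C5 carbon, C4, C3 and CH2OH carbon of the target) is a succinyl unit, and C2 and C6 (C2 and the benzylic CH2 of the target) are ArCH–O carbons, i.e. aldol carbons.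
- The two ring CH2 groups (C4, C8) are taken back to lactone carbonyls: bis-lactol reduction and deoxygenation from the 4,8-dione.
- The dilactone is cut at C1–C2 and C5–C6 (two aldol bonds) and at both lactone C(=O)–O bonds: succinyl bis-imide plus two molecules of 3,4,5-trimethoxybenzaldehyde; both rings form in this step, the second lactone after the first.
- The bis-imide comes from succinyl chloride and two molecules of (S)-4-benzyl-1,3-oxazolidin-2-one.

Key step: step 2

Remark on the chemistry: both imides are enolised before the aldehyde is added, so that no enolisation is needed beside an aldolate or a lactone and the distal acyl group stays masked as an enolate until both aldol bonds exist. The all-S dilactone is what the (S)-benzyl auxiliary should deliver and what the (2S,3R,4R) target requires; the ring-fusion descriptors change from S to R on C=O → CH2 by priority only.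

**Route**

Step 1
Reactants: 1 succinyl chloride; 2 (S)-4-benzyl-1,3-oxazolidin-2-one (2 equiv)
Product: 4 bis-imide 1,4-bis[(4S)-4-benzyl-2-oxo-1,3-oxazolidin-3-yl]butane-1,4-dione, via lithium oxazolidinide 3 (not isolated)
Conditions: 2 (2.1 equiv), n-BuLi (2.05 equiv), THF, −78 °C; then 1 (1.0 equiv), −78 → 0 °C
Reagents that add atoms: none
Why: Double N-acylation of the lithium oxazolidinide by the diacid chloride is standard imide formation (nucleophilic acyl substitution); the auxiliary stereocentre is not involved and addition at −78 °C suppresses ketene formation from 1.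

Step 2
Reactants: 4 bis-imide; 5 3,4,5-trimethoxybenzaldehyde (two molecules incorporated)
Product: 9 exo,exo-dilactone (1S,2S,5S,6S)-2,6-bis(3,4,5-trimethoxyphenyl)-3,7-dioxabicyclo[3.3.0]octane-4,8-dione, via bis(dibutylboron enolate) 6 (not isolated), via bis-aldol diol 7 (not isolated), via hydroxy lactone imide 8 (not isolated)
Conditions: Bu2BOTf (2.4 equiv), i-Pr2NEt (3.0 equiv), CH2Cl2, 0 °C; 5 (2.5 equiv), −78 → 0 °C; pH 7 buffer (NaH2PO4/Na2HPO4), MeOH, 30% H2O2, 0 °C; then DMAP (cat.), CH2Cl2, rt
Reagents that add atoms: none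
Why: Proposed new method: double soft enolisation (Bu2BOTf, i-Pr2NEt) of both imides before the aldehyde is present should give the (1Z,3Z)-bis(boron enolate) 6, in which the distal acyl group stays masked until both C–C bonds exist, and each enolate then adds to 5 through a closed Zimmerman–Traxler chair to form the C1–C2 and C5–C6 bonds of the bicycle. The closest known reaction type is the Evans boron syn-aldol of N-succinyl oxazolidinone half-esters with lactonisation to paraconic esters, here run on both ends of one succinyl unit, and the double soft enolisation has its analogy in the conversion of succinic anhydride into 2,5-bis(silyloxy)furans. The dipole-opposed (S)-benzyloxazolidinone shields the same enolate face at both α-carbons (both S, the later ring-fusion carbons C1 and C5) and the Z geometry in the chair sets each carbinol carbon syn to it (both S, the later C2 and C6). Once the B–O bonds are cleaved, the hydroxyl on each carbinol carbon of 7 closes a γ-lactone by 5-exo-trig acyl substitution on the distal imide carbonyl, first to 8 and then to 9, each closure releasing one molecule of 2; attack on the proximal carbonyl would need a four-membered ring. The second lactone can only form cis-fused, which the like configuration of the two α-carbons provides, and the syn relation leaves each aryl group trans to the neighbouring ring-fusion substituent, that is exo. The step needs auxiliary control at both enolates, and the open point is whether the stereocentres already formed beside the second enolate are matched with the auxiliary in the second addition.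

Step 3
Reactants: 9 exo,exo-dilactone
Product: 10 bis-lactol (1S,2S,5S,6S)-2,6-bis(3,4,5-trimethoxyphenyl)-3,7-dioxabicyclo[3.3.0]octane-4,8-diol (mixture of anomers)
Conditions: i-Bu2AlH (2.4 equiv), CH2Cl2, −78 °C; MeOH quench, then aqueous KNaC4H4O6
Reagents that add atoms: none
Why: Partial reduction of a γ-lactone with i-Bu2AlH at −78 °C stops at the aluminium hemiacetal and gives the lactol on work-up; the aryl ethers and the four stereocentres are inert and the two new anomeric centres are removed in step 4.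

Step 4
Reactants: 10 bis-lactol
Product: 11 furofuran (1R,2S,5R,6S)-2,6-bis(3,4,5-trimethoxyphenyl)-3,7-dioxabicyclo[3.3.0]octane
Conditions: Et3SiH (6 equiv), BF3·OEt2 (3 equiv), CH2Cl2, −78 → −20 °C
Reagents that add atoms: none
Why: Reductive deoxygenation of lactols (ionic hydrogenation): BF3 ionises each anomeric C–OH to the cyclic oxocarbenium ion and Et3SiH delivers hydride; no stereocentre is formed and the low temperature should keep the benzylic C–O bonds from ionising.

Step 5
Reactants: 11 furofuran
Product: 12 [(2S,3R,4R)-2-(3,4,5-trimethoxyphenyl)-4-[(3,4,5-trimethoxyphenyl)methyl]oxolan-3-yl]methanol (CNP0321241.1)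
Conditions: H2 (1 atm), Pd/C (10 wt% Pd), EtOH–AcOH, rt, stopped when 11 is consumed
Reagents that add atoms: none
Why: Heterogeneous hydrogenolysis of a benzylic C–O bond; the two benzylic ether bonds of 11 are exchanged by the twofold axis so either cleavage gives 12, the cleaved carbon becomes CH2 while C2, C3 and C4 are untouched, and opening of the strained cis-fused bicycle should be faster than cleavage of the monocyclic product.

**Compound list**

1 | succinyl chloride (butanedioyl dichloride) | O=C(Cl)CCC(=O)Cl | starting material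
2 | (S)-4-benzyl-1,3-oxazolidin-2-one | O=C1N[C@@H](Cc2ccccc2)CO1 | starting material
3 | lithium (S)-4-benzyl-2-oxo-1,3-oxazolidin-3-ide | [Li+].O=C1[N-][C@@H](Cc2ccccc2)CO1 | intermediate (not isolated)
4 | 1,4-bis[(4S)-4-benzyl-2-oxo-1,3-oxazolidin-3-yl]butane-1,4-dione | O=C(CCC(=O)N1[C@@H](Cc2ccccc2)COC1=O)N1[C@@H](Cc2ccccc2)COC1=O | intermediate
5 | 3,4,5-trimethoxybenzaldehyde | COc1cc(C=O)cc(OC)c1OC | starting material
6 | (1Z,3Z)-1,4-bis[(4S)-4-benzyl-2-oxo-1,3-oxazolidin-3-yl]-1,4-bis(dibutylboranyloxy)buta-1,3-diene | CCCCB(CCCC)O/C(N1[C@@H](Cc2ccccc2)COC1=O)=C\C=C(/OB(CCCC)CCCC)N1[C@@H](Cc2ccccc2)COC1=O | intermediate (not isolated)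
7 | (2S,3S)-1,4-bis[(4S)-4-benzyl-2-oxo-1,3-oxazolidin-3-yl]-2,3-bis[(S)-hydroxy(3,4,5-trimethoxyphenyl)methyl]butane-1,4-dione | O=C(N1[C@@H](Cc2ccccc2)COC1=O)[C@H]([C@H](O)c1cc(OC)c(OC)c(OC)c1)[C@@H]([C@H](O)c1cc(OC)c(OC)c(OC)c1)C(=O)N1[C@@H](Cc2ccccc2)COC1=O | intermediate (not isolated)
8 | (4S)-4-benzyl-3-{(2S,3S,4S)-4-[(S)-hydroxy(3,4,5-trimethoxyphenyl)methyl]-5-oxo-2-(3,4,5-trimethoxyphenyl)oxolane-3-carbonyl}-1,3-oxazolidin-2-one | O=C(N1[C@@H](Cc2ccccc2)COC1=O)[C@@H]3[C@@H](c1cc(OC)c(OC)c(OC)c1)OC(=O)[C@@H]3[C@H](O)c1cc(OC)c(OC)c(OC)c1 | intermediate (not isolated)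
9 | (1S,2S,5S,6S)-2,6-bis(3,4,5-trimethoxyphenyl)-3,7-dioxabicyclo[3.3.0]octane-4,8-dione (cis-fused, both aryl groups exo) | O=C1O[C@H](c3cc(OC)c(OC)c(OC)c3)[C@H]2C(=O)O[C@H](c3cc(OC)c(OC)c(OC)c3)[C@@H]12 | intermediate
10 | (1S,2S,5S,6S)-2,6-bis(3,4,5-trimethoxyphenyl)-3,7-dioxabicyclo[3.3.0]octane-4,8-diol (anomers at C4 and C8) | OC1O[C@H](c3cc(OC)c(OC)c(OC)c3)[C@H]2C(O)O[C@H](c3cc(OC)c(OC)c(OC)c3)[C@@H]12 | intermediate
11 | (1R,2S,5R,6S)-2,6-bis(3,4,5-trimethoxyphenyl)-3,7-dioxabicyclo[3.3.0]octane | C1O[C@H](c3cc(OC)c(OC)c(OC)c3)[C@H]2CO[C@H](c3cc(OC)c(OC)c(OC)c3)[C@@H]12 | intermediate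
12 | [(2S,3R,4R)-2-(3,4,5-trimethoxyphenyl)-4-[(3,4,5-trimethoxyphenyl)methyl]oxolan-3-yl]methanol | COc1cc(C[C@H]2CO[C@H](c3cc(OC)c(OC)c(OC)c3)[C@H]2CO)cc(OC)c1OC | target

**Step count and risks**

Total steps: 5. Longest linear sequence: 5 (1 and 2 → 4 → 9 → 10 → 11 → 12).

Steps most likely to fail:

1. Step 2 (key step, proposed new method). The second enolisation may stall, or the second aldol addition may run with the wrong facial sense beside the stereocentres already formed. The result would be a mono-aldol lactone or an unlike bis-adduct that cannot close the second ring. The fallback uses known lactone-lignan chemistry, brings the benzylic CH2 in as a benzyl group from the start, sets out from 2 and 5 and comes back at 12.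
   - Commercial 3-(3,4,5-trimethoxyphenyl)propanoic acid F1 is converted with (COCl)2 and cat. DMF in CH2Cl2 into 3-(3,4,5-trimethoxyphenyl)propanoyl chloride F2, which acylates 3 (from 2 and n-BuLi, THF, −78 °C) to (4S)-4-benzyl-3-[3-(3,4,5-trimethoxyphenyl)propanoyl]-1,3-oxazolidin-2-one F3.
   - Evans alkylation (NaN(SiMe3)2, THF, −78 °C; BrCH2CO2t-Bu) on the enolate face away from the auxiliary benzyl group should give tert-butyl (3R)-4-[(4S)-4-benzyl-2-oxo-1,3-oxazolidin-3-yl]-4-oxo-3-[(3,4,5-trimethoxyphenyl)methyl]butanoate F4.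
   - LiBH4 (THF, H2O, 0 °C) removes the auxiliary to give tert-butyl (3R)-4-hydroxy-3-[(3,4,5-trimethoxyphenyl)methyl]butanoate F5, and CF3CO2H in CH2Cl2 closes (4R)-4-[(3,4,5-trimethoxyphenyl)methyl]oxolan-2-one F6.
   - The lithium enolate of F6 (LiN(i-Pr)2, THF, −78 °C) should add to 5 trans to the benzyl group to give (3S,4R)-3-[hydroxy(3,4,5-trimethoxyphenyl)methyl]-4-[(3,4,5-trimethoxyphenyl)methyl]oxolan-2-one F7 as a mixture at the carbinol carbon.
   - LiAlH4 (THF, 0 °C) should give (2R,3R)-2-(hydroxymethyl)-1-(3,4,5-trimethoxyphenyl)-3-[(3,4,5-trimethoxyphenyl)methyl]butane-1,4-diol F8.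
   - Camphorsulfonic acid in CH2Cl2 ionises the benzylic alcohol of F8, and the primary hydroxyl on the benzyl-bearing carbon closes the oxolane with the aryl group trans to the CH2OH group, to give 12. The carbinol mixture in F7 and F8 is of no consequence because that centre is set in the cationic ring closure.

2. Step 5. Cleavage of the second benzylic C–O bond may set in before 11 is consumed (over-reduction to the ring-opened diol). The fallback sets out from 11 and comes back at 12.
   - The hydrogenolysis is run to completion (H2, Pd(OH)2/C, EtOH, AcOH) to the twofold-symmetric (2R,3R)-2,3-bis[(3,4,5-trimethoxyphenyl)methyl]butane-1,4-diol F9.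
   - One ring is then closed again oxidatively: DDQ (1 equiv, CH2Cl2, 0 °C) abstracts a benzylic hydride and the hydroxyl four atoms away traps the cation as the 2-aryl oxolane, the aryl group expected trans to the neighbouring CH2OH. The two benzylic positions of F9 are equivalent, so no site selection is needed.

3. Step 4. BF3 may ionise the benzylic C–O bonds of the electron-rich aryl ethers, leading to epimerisation, Friedel–Crafts closure or reductive ring opening. The fallback avoids cationic conditions, sets out from 9 and comes back at 11.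
   - LiAlH4 (THF, 0 °C → rt) reduces both lactones to (1S,2R,3R,4S)-2,3-bis(hydroxymethyl)-1,4-bis(3,4,5-trimethoxyphenyl)butane-1,4-diol F10.
   - MsCl (2.2 equiv) in pyridine at 0 °C → rt sulfonylates the two primary hydroxyls to (2R,3R)-2,3-bis[(S)-hydroxy(3,4,5-trimethoxyphenyl)methyl]butane-1,4-diyl dimethanesulfonate F11.
   - Each benzylic hydroxyl of F11 then displaces the mesylate on the other branch (5-exo-tet, no stereocentre touched) to give 11.

**Further compounds**

F1 | step 2 | 3-(3,4,5-trimethoxyphenyl)propanoic acid | COc1cc(CCC(=O)O)cc(OC)c1OC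
F2 | step 2 | 3-(3,4,5-trimethoxyphenyl)propanoyl chloride | COc1cc(CCC(=O)Cl)cc(OC)c1OC
F3 | step 2 | (4S)-4-benzyl-3-[3-(3,4,5-trimethoxyphenyl)propanoyl]-1,3-oxazolidin-2-one | COc1cc(CCC(=O)N2[C@@H](Cc3ccccc3)COC2=O)cc(OC)c1OC
F4 | step 2 | tert-butyl (3R)-4-[(4S)-4-benzyl-2-oxo-1,3-oxazolidin-3-yl]-4-oxo-3-[(3,4,5-trimethoxyphenyl)methyl]butanoate | COc1cc(C[C@H](CC(=O)OC(C)(C)C)C(=O)N2[C@@H](Cc3ccccc3)COC2=O)cc(OC)c1OC
F5 | step 2 | tert-butyl (3R)-4-hydroxy-3-[(3,4,5-trimethoxyphenyl)methyl]butanoate | COc1cc(C[C@H](CC(=O)OC(C)(C)C)CO)cc(OC)c1OC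
F6 | step 2 | (4R)-4-[(3,4,5-trimethoxyphenyl)methyl]oxolan-2-one | COc1cc(C[C@H]2COC(=O)C2)cc(OC)c1OC
F7 | step 2 | (3S,4R)-3-[hydroxy(3,4,5-trimethoxyphenyl)methyl]-4-[(3,4,5-trimethoxyphenyl)methyl]oxolan-2-one (carbinol epimers) | COc1cc(C[C@H]2COC(=O)[C@@H]2C(O)c2cc(OC)c(OC)c(OC)c2)cc(OC)c1OC
F8 | step 2 | (2R,3R)-2-(hydroxymethyl)-1-(3,4,5-trimethoxyphenyl)-3-[(3,4,5-trimethoxyphenyl)methyl]butane-1,4-diol (C1 epimers) | COc1cc(C[C@@H](CO)[C@H](CO)C(O)c2cc(OC)c(OC)c(OC)c2)cc(OC)c1OC
F9 | step 5 | (2R,3R)-2,3-bis[(3,4,5-trimethoxyphenyl)methyl]butane-1,4-diol | COc1cc(C[C@@H](CO)[C@H](CO)Cc2cc(OC)c(OC)c(OC)c2)cc(OC)c1OC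
F10 | step 4 | (1S,2R,3R,4S)-2,3-bis(hydroxymethyl)-1,4-bis(3,4,5-trimethoxyphenyl)butane-1,4-diol | OC[C@H]([C@H](O)c1cc(OC)c(OC)c(OC)c1)[C@@H]([C@H](O)c1cc(OC)c(OC)c(OC)c1)CO
F11 | step 4 | (2R,3R)-2,3-bis[(S)-hydroxy(3,4,5-trimethoxyphenyl)methyl]butane-1,4-diyl dimethanesulfonate | CS(=O)(=O)OC[C@H]([C@H](O)c1cc(OC)c(OC)c(OC)c1)[C@@H]([C@H](O)c1cc(OC)c(OC)c(OC)c1)COS(C)(=O)=O
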